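The amounts I had were three earlier runs, which ended with 27 %, 21 % and 16 % of target.

the same everywhere: starting material 20 mM
- east: second substrate 0.18 equiv; reagent 1.8 equiv; free catalyst 0.81 mol%; run made earlier
- south: second substrate 0.63 equiv; reagent 1.8 equiv; free catalyst 0.81 mol%; run made earlier
- south-west: second substrate 0.50 equiv; reagent 1.8 equiv; free catalyst 0.59 mol%; run made earlier
- ochre: second substrate 0.250 equiv; reagent 2.70 equiv; free catalyst 0.2 mol%; time 1.0 h
- amber: second substrate 0.340 equiv; reagent 1.80 equiv; free catalyst 1.5 mol%; time 1.0 h
- grey: second substrate 0.500 equiv; reagent 1.80 equiv; free catalyst 0.81 mol%; time 1.0 h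
- teal: second substrate 1.00 equiv; reagent 1.80 equiv; free catalyst 0.81 mol%; time 1.0 h
- green: second substrate 0.500 equiv; reagent 7.20 equiv; free catalyst 0.81 mol%; time 1.0 h
- violet: second substrate 0.340 equiv; reagent 7.20 equiv; free catalyst 0.81 mol%; time 1.0 h

| run | time / min | target / % |
|---|---|---|
| east | 15.0 | 9 |
| east | 30.0 | 15 |
| east | 50.0 | 23 |
| east | 60.0 | 27 |
| south | 8.00 | 5 |
| south | 20.0 | 8 |
| south | 40.0 | 16 |
| south | 60.0 | 21 |
| south-west | 8.00 | 0 |
| south-west | 20.0 | 6 |
| south-west | 40.0 | 11 |
| south-west | 60.0 | 16 |

(standard deviation of a reading: 1.5 percentage points)

- the flasks put in order of amount of target, in percent of the starting material charged, best first, at 1.0 h (ochre / amber / grey / teal / green / violet)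
- the amount of target, in percent of the starting material charged of the flask you put first, at 1.0 h
- the amount of target, in percent of the starting material charged of the flask you put last, at 1.0 h

- a reading or a percentage of target counts all its forms, free or not

Percent of target, divided by mol% of catalyst and by the time, gives the turnover rate, the times one catalyst serves in an hour. I took it from the south-west run, whose second substrate is grey's:

turnover rate = 16 % / 0.59 mol% / 1 h = 27.1 /h

Catalyst came first. By hand, at a steady turnover rate, target should follow the loading, and the south run, at 0.81 mol%, gave 25.9 /h, though the two runs also differ in second substrate and a reading carries a scatter of 1.5 percentage points. So I reckoned: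

grey: 27.1 /h × 0.81 mol% × 1.0 h = 22.0 %

amber: 27.1 /h × 1.5 mol% × 1.0 h = 40.6 %

Second substrate came next. By hand I expected more of it to hold catalyst back, and the east run, at 0.18 equiv, turned over at 33.3 /h, faster than the south run at 0.63 equiv. Teal, at 1.00 equiv, therefore belonged below grey.

Reagent came last. It stood at 1.8 equiv in the earlier runs, so my reckoning stops there. The forecast went on by assuming “roughly doubling the rate at 7.2 equiv”, and it gave violet > green > amber > grey > teal > ochre, with 45 % for violet and 8 % for ochre. Those two numbers are the forecast's, not mine.

The flasks gave violet > green > amber > grey > teal > ochre, with violet at 43.0 % and ochre at 10.0 %.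

    crystals ⇌ target, rate k1*(cs1 - [target]) while solid is left; crystals form when [target] > cs1 (solubility = 6.70 mM, k = 64.1 /h)
    reagent + catalyst intermediate B → free catalyst + second product (k = 915 /M/h)
    target → over-reaction product (k = 6.35 × 10⁻⁴ /h)
    reagent + catalyst intermediate A → free catalyst + target (k = 17900 /M/h)
    2 catalyst intermediate A ⇌ resting dimer, settled at all times (K = 2.71 × 10⁵ /M)
    starting material + free catalyst ⇌ catalyst intermediate A (K = 34.8 /M, k = 4480 /M/h)
    second substrate + free catalyst ⇌ catalyst intermediate B (K = 940 /M, k = 3560 /M/h)

The forecast stands, and a run would overturn it by putting green above violet, which lie 1.8 points apart. Grey turned over at 26.3 /h, near the 27.1 /h I carried, and ochre at 50.1 /h. In ochre at 1.00 h, catalyst intermediate A had a half-life against reagent of 0.045 min, shorter than the 0.52 min of free catalyst by forward capture of starting material alone. Scaling ochre's turnover rate with starting material, with equivalents, loading and time held, gives 17.0 % at 34 mM. Ochre's recipe at that amount gave 16.4 %.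

The earlier runs and the new flask are calculated for substances that don't exist; scatter was added.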